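**Retrosynthetic overview**
1. Miyabenol A (21) comes from its octabenzyl ether 20 by global debenzylation; every phenol except the one in use stays benzyl-protected.
2. Each trans-2,3-diaryl-2,3-dihydrobenzofuran comes from an α,α-diaryl keto-phenol: a dynamic-kinetic-resolution reduction fixes C3, then SN1 closure of the C2–O bond gives the trans ring (catalyst enantiomer alternated to give R,R / S,S / R,R).
3. Key disconnection, used three times: the C3–C3a bond (ketone α-carbon to phenol ortho-carbon) from a free phenol and one common α-aryl-α-diazoketone 6 acting as an enolonium (α-keto cation) equivalent, so two inherently nucleophilic carbons are joined.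
4. Building blocks: 6 from 5-bromoresorcinol and 4'-(benzyloxy)acetophenone (α-arylation, diazo transfer); the first phenol 8 is 3,4'-di-O-benzylresveratrol.
5. Ring order (forward, chain grows from the stilbene end): dihydrofuran ring A (step 7), ring B (step 9), ring C (step 11).

Assumption: reagents that only deliver a protecting group or the diazo nitrogen are given by name and SMILES in the step and carry no compound number; the sense of each ketone reduction is assigned by the Felkin–Anh model, and because C2 is reset in the SN1 closure the mirror-image catalyst would be used if the other C3 epimer proved the fast-reacting one.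

**Route**

Step 1
Reactants: 1 5-bromoresorcinol
Product: 2 3-(benzyloxy)-5-bromophenol
Conditions: BnBr (1.0 equiv), K2CO3 (1.1 equiv), acetone, 50 °C; chromatography (diol and diether recycled)
Reagents that add atoms: benzyl bromide, BrCc1ccccc1
Why: Williamson etherification of a symmetrical diol under statistical control gives the mono-ether (about 45 %), which differentiates the two ring oxygens once for all three chain-extension units; no stereocentre.

Step 2
Reactants: 2 3-(benzyloxy)-5-bromophenol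
Product: 3 [3-(benzyloxy)-5-bromophenoxy]triisopropylsilane
Conditions: TIPSCl (1.2 equiv), imidazole (2.5 equiv), DMF, rt
Reagents that add atoms: chlorotriisopropylsilane, CC(C)[Si](Cl)(C(C)C)C(C)C
Why: standard silylation of a phenol; the triisopropylsilyl ether is the temporary group that survives base, Lewis acid and transfer hydrogenation and is later removed by fluoride in the presence of benzyl ethers.

Step 3
Reactants: 3 [3-(benzyloxy)-5-bromophenoxy]triisopropylsilane; 4 1-[4-(benzyloxy)phenyl]ethanone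
Product: 5 1-[4-(benzyloxy)phenyl]-2-[3-(benzyloxy)-5-(triisopropylsilyloxy)phenyl]ethan-1-one
Conditions: Pd2(dba)3 (1.5 mol%), Xantphos (3.6 mol%), K3PO4 (2.3 equiv), 4 (1.3 equiv), toluene, 80 °C
Reagents that add atoms: none
Why: palladium-catalysed α-arylation of a methyl ketone (Buchwald–Hartwig type) with a wide-bite-angle ligand gives the mono-arylated deoxybenzoin, and the mild phosphate base spares the aryl silyl ether.

Step 4
Reactants: 5 1-[4-(benzyloxy)phenyl]-2-[3-(benzyloxy)-5-(triisopropylsilyloxy)phenyl]ethan-1-one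
Product: 6 1-[4-(benzyloxy)phenyl]-2-[3-(benzyloxy)-5-(triisopropylsilyloxy)phenyl]-2-diazoethan-1-one
Conditions: p-ABSA (1.3 equiv), DBU (1.5 equiv), MeCN, 0 °C to rt
Reagents that add atoms: 4-acetamidobenzenesulfonyl azide, CC(=O)Nc1ccc(cc1)S(=O)(=O)N=[N+]=[N-]
Why: Regitz diazo transfer to the doubly activated benzylic methylene of a deoxybenzoin gives the stable α-aryl-α-diazoketone that serves as the common electrophilic monomer.

Step 5
Reactants: 7 resveratrol
Product: 8 3-(benzyloxy)-5-[(E)-2-(4-(benzyloxy)phenyl)ethenyl]phenol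
Conditions: BnBr (2.0 equiv), K2CO3 (2.2 equiv), acetone, reflux; chromatography (about 35–40 %, lower ethers recycled)
Reagents that add atoms: benzyl bromide, BrCc1ccccc1
Why: Williamson etherification in which the most acidic 4'-OH reacts first and one of the two equivalent resorcinol OH groups second, leaving the single free phenol that directs and later closes ring A.

Step 6
Reactants: 8 3-(benzyloxy)-5-[(E)-2-(4-(benzyloxy)phenyl)ethenyl]phenol; 6 1-[4-(benzyloxy)phenyl]-2-[3-(benzyloxy)-5-(triisopropylsilyloxy)phenyl]-2-diazoethan-1-one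
Product: 9 two-unit keto-phenol (epimers at the new CH)
Conditions: B(C6F5)3 (10 mol%), 6 (1.3 equiv, added over 2 h), CH2Cl2, 0 °C to rt; Et3N quench
Reagents that add atoms: none
Why: Proposed new method: B(C6F5)3 binds the ketone oxygen of 6 so that loss of N2 leaves an electrophilic α-carbon (a boron-enolate-stabilised α-keto cation, an enolonium equivalent), which the hydrogen-bonded phenol attacks through the ortho carbon that is also para to its benzyloxy group (the ring carbon between OH and the styryl group) before proton transfer re-aromatises the ring; the closest known reaction is the B(C6F5)3-catalysed ortho-selective C–H alkylation of free phenols by α-aryl-α-diazoesters, and the new CH stereocentre is deliberately left as an epimerisable mixture.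

Step 7
Reactants: 9 two-unit keto-phenol
Product: 12 two-unit phenol (ring A closed; 2R,3R), via (1R,2R)-carbinol 10 (not isolated), via ring A silyl ether 11 (not isolated)
Conditions: RuCl(p-cymene)[(R,R)-TsDPEN] (5 mol%), HCO2H (5 equiv), Et3N (6 equiv), DMF, 40 °C; extractive work-up; then CSA (20 mol%), CH2Cl2, 0 °C; then TBAF (1.5 equiv), AcOH (1.5 equiv), THF, 0 °C
Reagents that add atoms: none
Why: Proposed new method: the doubly benzylic α-hydrogen lets the two epimers of 9 interconvert through the enol in the amine/formate medium faster than they are reduced, and the (R,R)-catalyst, which gives R carbinols from aryl ketones, reduces the Felkin–Anh-matched epimer (bulky 2,6-disubstituted aryl anti to hydride) to the (1R,2R)-carbinol (closest known reaction: Noyori–Ikariya transfer hydrogenation with dynamic kinetic resolution of benzoins and α-substituted aryl ketones); acid then ionises the p-benzyloxybenzylic alcohol and the neighbouring phenol closes the five-membered ring by SN1 to the favoured 2,3-trans ether, so only the C3 configuration has to be set by the reduction, and fluoride frees the phenol for the next coupling.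

Step 8
Reactants: 12 two-unit phenol; 6 1-[4-(benzyloxy)phenyl]-2-[3-(benzyloxy)-5-(triisopropylsilyloxy)phenyl]-2-diazoethan-1-one
Product: 13 three-unit keto-phenol (epimers at the new CH)
Conditions: B(C6F5)3 (15 mol%), 6 (1.5 equiv, added over 2 h), CH2Cl2, rt; Et3N quench
Reagents that add atoms: none
Why: Proposed new method: same boron-activated enolonium-type α-carbon of 6 as in step 6, now attacked by the only free phenol of 12 at its ortho carbon para to OBn (between OH and the ring A attachment), the benzyl-capped older ring lacking the hydrogen-bond delivery; closest known reaction is again the B(C6F5)3-catalysed ortho C–H alkylation of phenols by α-aryl-α-diazoesters, and the new CH is left as an epimer mixture.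

Step 9
Reactants: 13 three-unit keto-phenol
Product: 16 three-unit phenol (ring B closed; 2S,3S), via (1S,2S)-carbinol 14 (not isolated), via ring B silyl ether 15 (not isolated)
Conditions: RuCl(p-cymene)[(S,S)-TsDPEN] (5 mol%), HCO2H (5 equiv), Et3N (6 equiv), DMF, 40 °C; extractive work-up; then CSA (20 mol%), CH2Cl2, 0 °C; then TBAF (1.5 equiv), AcOH (1.5 equiv), THF, 0 °C
Reagents that add atoms: none
Why: Proposed new method: as in step 7 the ketone epimerises at the α-carbon while the mirror-image (S,S)-catalyst selects the Felkin–Anh-matched epimer to give the (1S,2S)-carbinol (closest known reaction: Noyori–Ikariya dynamic-kinetic-resolution transfer hydrogenation), SN1 closure by the adjacent phenol then gives the trans (2S,3S) ring B, and fluoride unmasks the next phenol; ring A is untouched.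

Step 10
Reactants: 16 three-unit phenol; 6 1-[4-(benzyloxy)phenyl]-2-[3-(benzyloxy)-5-(triisopropylsilyloxy)phenyl]-2-diazoethan-1-one
Product: 17 four-unit keto-phenol (epimers at the new CH)
Conditions: B(C6F5)3 (15 mol%), 6 (2.0 equiv, added over 3 h), CH2Cl2, rt; Et3N quench
Reagents that add atoms: none
Why: Proposed new method: third use of the boron-activated diazoketone as an α-keto cation equivalent, attacked by the single free phenol of 16 at the ortho carbon para to OBn (between OH and the ring B attachment); closest known reaction is the B(C6F5)3-catalysed ortho C–H alkylation of phenols by α-aryl-α-diazoesters, and the new CH is left as an epimer mixture.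

Step 11
Reactants: 17 four-unit keto-phenol
Product: 20 four-unit phenol (ring C closed; 2R,3R; octa-O-benzyl-miyabenol A), via (1R,2R)-carbinol 18 (not isolated), via ring C silyl ether 19 (not isolated)
Conditions: RuCl(p-cymene)[(R,R)-TsDPEN] (5 mol%), HCO2H (5 equiv), Et3N (6 equiv), DMF, 40 °C; extractive work-up; then CSA (20 mol%), CH2Cl2, 0 °C; then TBAF (1.5 equiv), AcOH (1.5 equiv), THF, 0 °C
Reagents that add atoms: none
Why: Proposed new method: dynamic-kinetic-resolution transfer hydrogenation with the (R,R)-catalyst as in step 7 gives the (1R,2R)-carbinol (closest known reaction: Noyori–Ikariya reduction of configurationally labile α-substituted aryl ketones), SN1 closure gives the trans (2R,3R) ring C, and fluoride removes the last silyl group; rings A and B are untouched.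

Step 12
Reactants: 20 four-unit phenol (octa-O-benzyl-miyabenol A)
Product: 21 miyabenol A
Conditions: BCl3 (1 M in CH2Cl2, 24 equiv), C6HMe5 (40 equiv), CH2Cl2, −78 to −40 °C; aqueous work-up
Reagents that add atoms: none
Why: Lewis-acid debenzylation with the non-basic cation scavenger pentamethylbenzene at low temperature cleaves all eight aryl benzyl ethers while leaving the stilbene and the three dihydrofuran C–O bonds intact, so no stereocentre is affected.

**Compound list**

1 | 5-bromoresorcinol (5-bromobenzene-1,3-diol) | Oc1cc(O)cc(Br)c1 | starting material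
2 | 3-(benzyloxy)-5-bromophenol | Oc1cc(Br)cc(OCc2ccccc2)c1 | intermediate
3 | [3-(benzyloxy)-5-bromophenoxy]triisopropylsilane | CC(C)[Si](Oc1cc(Br)cc(OCc2ccccc2)c1)(C(C)C)C(C)C | intermediate
4 | 1-[4-(benzyloxy)phenyl]ethanone | CC(=O)c1ccc(OCc2ccccc2)cc1 | starting material
5 | 1-[4-(benzyloxy)phenyl]-2-[3-(benzyloxy)-5-(triisopropylsilyloxy)phenyl]ethan-1-one | O=C(Cc1cc(OCc2ccccc2)cc(O[Si](C(C)C)(C(C)C)C(C)C)c1)c1ccc(OCc2ccccc2)cc1 | intermediate
6 | 1-[4-(benzyloxy)phenyl]-2-[3-(benzyloxy)-5-(triisopropylsilyloxy)phenyl]-2-diazoethan-1-one | [N-]=[N+]=C(C(=O)c1ccc(OCc2ccccc2)cc1)c1cc(OCc2ccccc2)cc(O[Si](C(C)C)(C(C)C)C(C)C)c1 | intermediate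
7 | resveratrol, (E)-5-[2-(4-hydroxyphenyl)ethenyl]benzene-1,3-diol | Oc1ccc(/C=C/c2cc(O)cc(O)c2)cc1 | starting material
8 | 3-(benzyloxy)-5-[(E)-2-(4-(benzyloxy)phenyl)ethenyl]phenol (3,4'-di-O-benzylresveratrol) | Oc1cc(OCc2ccccc2)cc(/C=C/c2ccc(OCc3ccccc3)cc2)c1 | intermediate
9 | 2-{4-(benzyloxy)-2-hydroxy-6-[(E)-2-(4-(benzyloxy)phenyl)ethenyl]phenyl}-1-[4-(benzyloxy)phenyl]-2-[3-(benzyloxy)-5-(triisopropylsilyloxy)phenyl]ethan-1-one, both C2 epimers (interconverting) | C(c6ccccc6)Oc1ccc(/C=C/c2cc(OCc6ccccc6)cc(O)c2C(c2cc(OCc6ccccc6)cc(O[Si](C(C)C)(C(C)C)C(C)C)c2)C(=O)c2ccc(OCc6ccccc6)cc2)cc1 | intermediate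
10 | (1R,2R)-alcohol of 9 (CH(OH) in place of C=O; C1 = carbinol carbon, C2 = triaryl-substituted CH) | C(c6ccccc6)Oc1ccc(/C=C/c2cc(OCc6ccccc6)cc(O)c2[C@@H](c2cc(OCc6ccccc6)cc(O[Si](C(C)C)(C(C)C)C(C)C)c2)[C@@H](O)c2ccc(OCc6ccccc6)cc2)cc1 | intermediate
11 | (2R,3R)-6-(benzyloxy)-2-[4-(benzyloxy)phenyl]-4-[(E)-2-(4-(benzyloxy)phenyl)ethenyl]-3-[3-(benzyloxy)-5-(triisopropylsilyloxy)phenyl]-2,3-dihydro-1-benzofuran (trans) | C(c6ccccc6)Oc1ccc(/C=C/c2cc(OCc6ccccc6)cc3c2[C@@H](c2cc(OCc6ccccc6)cc(O[Si](C(C)C)(C(C)C)C(C)C)c2)[C@H](c2ccc(OCc6ccccc6)cc2)O3)cc1 | intermediate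
12 | (2R,3R)-6-(benzyloxy)-2-[4-(benzyloxy)phenyl]-4-[(E)-2-(4-(benzyloxy)phenyl)ethenyl]-3-[3-(benzyloxy)-5-hydroxyphenyl]-2,3-dihydro-1-benzofuran (trans; a tetra-O-benzyl ε-viniferin-type phenol) | C(c6ccccc6)Oc1ccc(/C=C/c2cc(OCc6ccccc6)cc3c2[C@@H](c2cc(OCc6ccccc6)cc(O)c2)[C@H](c2ccc(OCc6ccccc6)cc2)O3)cc1 | intermediate
13 | 12 whose pendant ring carries, on the carbon between its OH and the ring A attachment, the group CH[3-(benzyloxy)-5-(triisopropylsilyloxy)phenyl]–C(=O)–[4-(benzyloxy)phenyl]; both epimers at that CH | C(c6ccccc6)Oc1ccc(/C=C/c2cc(OCc6ccccc6)cc3c2[C@@H](c2cc(OCc6ccccc6)cc(O)c2C(c2cc(OCc6ccccc6)cc(O[Si](C(C)C)(C(C)C)C(C)C)c2)C(=O)c2ccc(OCc6ccccc6)cc2)[C@H](c2ccc(OCc6ccccc6)cc2)O3)cc1 | intermediate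
14 | (1S,2S)-alcohol of 13 (new carbinol carbon S, adjacent triaryl-substituted CH S; ring A 2R,3R) | C(c6ccccc6)Oc1ccc(/C=C/c2cc(OCc6ccccc6)cc3c2[C@@H](c2cc(OCc6ccccc6)cc(O)c2[C@H](c2cc(OCc6ccccc6)cc(O[Si](C(C)C)(C(C)C)C(C)C)c2)[C@H](O)c2ccc(OCc6ccccc6)cc2)[C@H](c2ccc(OCc6ccccc6)cc2)O3)cc1 | intermediate
15 | bis(dihydrobenzofuran): ring A (2R,3R) as in 12, its C3 bonded to C4 of ring B, a trans-(2S,3S)-6-(benzyloxy)-2-[4-(benzyloxy)phenyl]-3-[3-(benzyloxy)-5-(triisopropylsilyloxy)phenyl]-2,3-dihydrobenzofuran | C(c6ccccc6)Oc1ccc(/C=C/c2cc(OCc6ccccc6)cc3c2[C@@H](c2cc(OCc6ccccc6)cc4c2[C@H](c2cc(OCc6ccccc6)cc(O[Si](C(C)C)(C(C)C)C(C)C)c2)[C@@H](c2ccc(OCc6ccccc6)cc2)O4)[C@H](c2ccc(OCc6ccccc6)cc2)O3)cc1 | intermediate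
16 | 15 with the silyl ether replaced by OH (pendant ring on ring B C3 = 3-(benzyloxy)-5-hydroxyphenyl) | C(c6ccccc6)Oc1ccc(/C=C/c2cc(OCc6ccccc6)cc3c2[C@@H](c2cc(OCc6ccccc6)cc4c2[C@H](c2cc(OCc6ccccc6)cc(O)c2)[C@@H](c2ccc(OCc6ccccc6)cc2)O4)[C@H](c2ccc(OCc6ccccc6)cc2)O3)cc1 | intermediate
17 | 16 whose pendant ring carries, on the carbon between its OH and the ring B attachment, the group CH[3-(benzyloxy)-5-(triisopropylsilyloxy)phenyl]–C(=O)–[4-(benzyloxy)phenyl]; both epimers at that CH | C(c6ccccc6)Oc1ccc(/C=C/c2cc(OCc6ccccc6)cc3c2[C@@H](c2cc(OCc6ccccc6)cc4c2[C@H](c2cc(OCc6ccccc6)cc(O)c2C(c2cc(OCc6ccccc6)cc(O[Si](C(C)C)(C(C)C)C(C)C)c2)C(=O)c2ccc(OCc6ccccc6)cc2)[C@@H](c2ccc(OCc6ccccc6)cc2)O4)[C@H](c2ccc(OCc6ccccc6)cc2)O3)cc1 | intermediate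
18 | (1R,2R)-alcohol of 17 (new carbinol carbon R, adjacent triaryl-substituted CH R; ring A 2R,3R; ring B 2S,3S) | C(c6ccccc6)Oc1ccc(/C=C/c2cc(OCc6ccccc6)cc3c2[C@@H](c2cc(OCc6ccccc6)cc4c2[C@H](c2cc(OCc6ccccc6)cc(O)c2[C@@H](c2cc(OCc6ccccc6)cc(O[Si](C(C)C)(C(C)C)C(C)C)c2)[C@@H](O)c2ccc(OCc6ccccc6)cc2)[C@@H](c2ccc(OCc6ccccc6)cc2)O4)[C@H](c2ccc(OCc6ccccc6)cc2)O3)cc1 | intermediate
19 | tris(dihydrobenzofuran): rings A (2R,3R) and B (2S,3S) as in 16, C3 of ring B bonded to C4 of ring C, a trans-(2R,3R)-6-(benzyloxy)-2-[4-(benzyloxy)phenyl]-3-[3-(benzyloxy)-5-(triisopropylsilyloxy)phenyl]-2,3-dihydrobenzofuran | C(c6ccccc6)Oc1ccc(/C=C/c2cc(OCc6ccccc6)cc3c2[C@@H](c2cc(OCc6ccccc6)cc4c2[C@H](c2cc(OCc6ccccc6)cc5c2[C@@H](c2cc(OCc6ccccc6)cc(O[Si](C(C)C)(C(C)C)C(C)C)c2)[C@H](c2ccc(OCc6ccccc6)cc2)O5)[C@@H](c2ccc(OCc6ccccc6)cc2)O4)[C@H](c2ccc(OCc6ccccc6)cc2)O3)cc1 | intermediate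
20 | 19 with the silyl ether replaced by OH: octa-O-benzyl-miyabenol A (free OH on the terminal 3,5-dioxygenated ring) | C(c6ccccc6)Oc1ccc(/C=C/c2cc(OCc6ccccc6)cc3c2[C@@H](c2cc(OCc6ccccc6)cc4c2[C@H](c2cc(OCc6ccccc6)cc5c2[C@@H](c2cc(OCc6ccccc6)cc(O)c2)[C@H](c2ccc(OCc6ccccc6)cc2)O5)[C@@H](c2ccc(OCc6ccccc6)cc2)O4)[C@H](c2ccc(OCc6ccccc6)cc2)O3)cc1 | intermediate
21 | miyabenol A (ring A 2R,3R; ring B 2S,3S; ring C 2R,3R; E-stilbene) | Oc1ccc(/C=C/c2cc(O)cc3c2[C@@H](c2cc(O)cc4c2[C@H](c2cc(O)cc5c2[C@@H](c2cc(O)cc(O)c2)[C@H](c2ccc(O)cc2)O5)[C@@H](c2ccc(O)cc2)O4)[C@H](c2ccc(O)cc2)O3)cc1 | target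

**Step count and risks**

Total steps: 12 (each reduction/ring closure/desilylation sequence is run without isolating intermediates and counted as one step). Longest linear sequence: 11 steps (steps 1–4, then 6–12).

Three steps most likely to fail:

Step 10 (the key coupling at its most hindered; steps 6 and 8 carry the same risks in milder form). The reacting carbon of 16 lies between the phenolic OH and a fully substituted benzylic carbon of a crowded three-unit chain. Attack at the carbon between the two oxygens, O–H insertion, or cyclodehydration of the keto-phenol to a benzofuran may win. Fallback, setting out from 16 (and from 3 for the aldehyde) and coming back at 17: the same ketone is assembled by acyl-anion addition to an ortho-quinone methide, so the hindered aryl–carbon bond is made with a small aldehyde and the C(=O)–CH bond is made second. Bromide 3 is lithiated (n-BuLi, THF, −78 °C) and formylated with DMF to 3-(benzyloxy)-5-(triisopropylsilyloxy)benzaldehyde F1. Phenol 16, F1 and TolSO2Na are condensed in aqueous HCO2H to the ortho-(α-sulfonylbenzyl)phenol F2. Cs2CO3 eliminates sulfinate from F2 to give the transient ortho-quinone methide F3. A thiazolium-derived carbene (3-benzyl-5-(2-hydroxyethyl)-4-methylthiazolium chloride, 20 mol%) converts 4-(benzyloxy)benzaldehyde into its Breslow intermediate, which adds 1,4 to F3 (Stetter-type) and re-aromatises to ketone 17.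

Step 9 (dynamic kinetic resolution against existing stereocentres; steps 7 and 11 share the mechanism). If α-epimerisation is slow in this crowded ketone, or the bias of ring A overrides the catalyst, ring B forms as a mixture. Fallback, setting out from 13 and coming back at 15: catalyst control is replaced by separation of diastereomers, which is possible because ring A is already a single enantiomer. NaBH4 (MeOH/THF, 0 °C) reduces 13 to the carbinol mixture F4. CSA in CH2Cl2 closes the ring (any cis ether equilibrates to trans through the benzylic cation) to give 15 together with its ring B (2R,3R) diastereomer F5. The two are separated by chromatography, and 15 is desilylated to 16 as in step 9.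

Step 12 (eight benzyl ethers on an acid-sensitive stilbene/dihydrobenzofuran polyphenol). Ionisation of the benzylic ring C–O bonds or Friedel–Crafts closure onto the stilbene could compete. Fallback, setting out from 20 and coming back at 21: the Lewis acid is avoided. NaSEt (excess, DMF, 110 °C, argon) cleaves the ethers by SN2 attack at the benzylic carbons. The crude phenolate is acetylated in the same flask (Ac2O, pyridine) to miyabenol A nonaacetate F6, which is stable and can be purified. Mild methanolysis (K2CO3, MeOH, 0 °C) then gives 21.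

**Further compounds**

F1 | step 10 | 3-(benzyloxy)-5-(triisopropylsilyloxy)benzaldehyde | O=Cc1cc(OCc2ccccc2)cc(O[Si](C(C)C)(C(C)C)C(C)C)c1
F2 | step 10 | 16 whose pendant ring carries, on the carbon between its OH and the ring B attachment, the group CH[3-(benzyloxy)-5-(triisopropylsilyloxy)phenyl](SO2-p-tolyl), both epimers at that CH | C(c6ccccc6)Oc1ccc(/C=C/c2cc(OCc6ccccc6)cc3c2[C@@H](c2cc(OCc6ccccc6)cc4c2[C@H](c2cc(OCc6ccccc6)cc(O)c2C(c2cc(OCc6ccccc6)cc(O[Si](C(C)C)(C(C)C)C(C)C)c2)S(=O)(=O)c2ccc(C)cc2)[C@@H](c2ccc(OCc6ccccc6)cc2)O4)[C@H](c2ccc(OCc6ccccc6)cc2)O3)cc1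
F3 | step 10 | ortho-quinone methide from F2 (pendant ring as 6-arylmethylidene-cyclohexa-2,4-dienone, transient) | C(c6ccccc6)Oc1ccc(/C=C/c2cc(OCc6ccccc6)cc3c2[C@@H](c2cc(OCc6ccccc6)cc4c2[C@H](C2=CC(OCc6ccccc6)=CC(=O)C2=Cc2cc(OCc6ccccc6)cc(O[Si](C(C)C)(C(C)C)C(C)C)c2)[C@@H](c2ccc(OCc6ccccc6)cc2)O4)[C@H](c2ccc(OCc6ccccc6)cc2)O3)cc1
F4 | step 9 | alcohol of 13 as the mixture of stereoisomers at the two new centres (ring A 2R,3R) | C(c6ccccc6)Oc1ccc(/C=C/c2cc(OCc6ccccc6)cc3c2[C@@H](c2cc(OCc6ccccc6)cc(O)c2C(c2cc(OCc6ccccc6)cc(O[Si](C(C)C)(C(C)C)C(C)C)c2)C(O)c2ccc(OCc6ccccc6)cc2)[C@H](c2ccc(OCc6ccccc6)cc2)O3)cc1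
F5 | step 9 | diastereomer of 15 with ring B (2R,3R) and ring A (2R,3R) | C(c6ccccc6)Oc1ccc(/C=C/c2cc(OCc6ccccc6)cc3c2[C@@H](c2cc(OCc6ccccc6)cc4c2[C@@H](c2cc(OCc6ccccc6)cc(O[Si](C(C)C)(C(C)C)C(C)C)c2)[C@H](c2ccc(OCc6ccccc6)cc2)O4)[C@H](c2ccc(OCc6ccccc6)cc2)O3)cc1
F6 | step 12 | miyabenol A nonaacetate | CC(=O)Oc1ccc(/C=C/c2cc(OC(C)=O)cc3c2[C@@H](c2cc(OC(C)=O)cc4c2[C@H](c2cc(OC(C)=O)cc5c2[C@@H](c2cc(OC(C)=O)cc(OC(C)=O)c2)[C@H](c2ccc(OC(C)=O)cc2)O5)[C@@H](c2ccc(OC(C)=O)cc2)O4)[C@H](c2ccc(OC(C)=O)cc2)O3)cc1
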